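## The problem

The target is the 7-methyl ether of 6,8''-biapigenin: two 5,7,4'-trioxygenated flavones joined by one C–C bond between C6 of unit 1 (unprimed locants, ring B primed) and C8'' of unit 2 (double-primed locants, ring B triple-primed). Both carbons of that bond lie between two oxygen-bearing carbons (C5/C7 and C7''/C8a''), so the biaryl is tetra-ortho-substituted, and a late coupling of two flavones would be hindered and would have to tell C6 from C8 on each partner. There is no stereogenic centre; the hindered C6–C8'' axis is the only stereogenic element, nothing in the molecule can control it, and no configuration is defined for it. Of the six phenolic oxygens only O7 of unit 1 is methylated, so five hydroxyls must travel protected and O7 must be singled out. The flavone rings do not survive rough treatment: hot mineral acid scrambles 6- and 8-substituted 5-hydroxyflavones by ring opening and reclosure (Wessely–Moser rearrangement), and strong nucleophilic base opens ring C or metallates C3. The feature that allows a biomimetic entry is ring A of unit 1: C4a carries the acyl carbon C4, C5, C7 and C8a carry oxygen, C8 carries hydrogen and C6 carries unit 2, which is the pattern of an acylphloroglucinol formed by Claisen folding of a cinnamoyl tetraketide arylated at C6. Such a chain can be stored as a 4-hydroxy-2-pyrone (lactone carbonyl = C5, pyrone C3 = C6, C4 = C7, C5 = C8, C6 = C8a), so the inter-unit bond can be made on a small pyrone before ring A exists. The remaining hazard is that the folded ring A has two hydroxyls ortho to the acyl group (on C5 and C8a), and only closure of ring C through the C8a oxygen gives the 6-linked isomer.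

## Retrosynthesis

Four O–benzyl bonds are cut last: target 17 comes from tetrabenzyl ether 16 by hydrogenolysis. Benzyl is preferred over methyl, which would need a selective demethylation beside the O7 methyl ether, and over acetal groups, which would not survive the iodine-mediated oxidation. Benzyl must also sit on the chelated O5'' early, to steer substitution of unit 2 to C8''. The forward step only has to leave the methyl ether and the two pyranone double bonds untouched.

The O7–CH3 bond is cut next, giving diol 15. Methylation is placed after ring C is closed and not on chalcone 13. In 13 three phenols compete and the most exposed one (on C8a) is the oxygen needed for ring C; in 15 the only other free hydroxyl is the chelated, flanked 5-OH. The forward reaction is a routine selective alkylation.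

Ring C of unit 1 is opened at O1–C2 and the C2=C3 unsaturation is taken back to the chalcone level. This leads through flavanone 14 to 2',4',6'-trihydroxychalcone 13. A chalcone is preferred over a 1,3-diketone because the cinnamoyl oxidation state is what the polyketide fold delivers, and because a catalytic-iodine oxidation needs no stoichiometric strong acid or base. The forward reaction must close through the hydroxyl on C8a and not through that on C5; the bias comes from the unit 2 ring on C6, which shields both faces of O5.

The key cut is C4a–C5 in ring A of unit 1. Breaking it turns acylphloroglucinol 13 into open-chain triketo ester 12, and lactonization of 12 between the C5 carboxyl and the C8a enol stores it as 4-hydroxy-2-pyrone 11. Compared with cutting the biaryl bond at this stage, this removes a hexasubstituted benzene ring in one move and leaves a precursor whose aryl-bearing carbon (pyrone C3) is an ordinary β-dicarbonyl carbon. The forward reaction must be chemoselective: Claisen folding instead of aldol folding, conjugate addition or cleavage of the chain.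

Pyrone 11 is cut at the pyrone C3–C8'' bond into iodonium ylide 6 and boronate 10. Making the inter-unit bond here exchanges a coupling of two fully substituted benzene rings for the arylation of a small heterocycle. It also fixes the position on unit 1 beyond doubt, since pyrone C3 can only become C6, and it gives two fragments of three steps each. The forward coupling must tolerate two ortho oxygens on each partner.

Ylide 6 is the trivalent-iodine derivative of pyrone 5. Pyrone 5 is cut at C4a–C4 into triacetic acid lactone 4 and Weinreb amide 3, and 3 is cut at its double bond into aldehyde 1 and phosphonate 2. The side chain is attached before the arylation because the dianion chemistry needs two equivalents of lithium amide, which the flavone of unit 2 would not tolerate reliably (metallation at C3''), whereas 4 does. Each cut removes one simple bond and ends in commercial materials.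

Boronate 10 is taken back through iodide 9 and tribenzyl ether 8 to apigenin 7. The skeleton of unit 2 is thus bought, and only the C8''–B bond has to be installed. Full O-alkylation, including O5'', is what directs the electrophile to C8'' and not to C6''.

## Roads not taken

Alternative 1: The cut runs through ring A of unit 2 (C4a''–C8a'' and C5''–C6''), which is built by a Danheiser benzannulation on a finished unit 1. Cyclobutenone A2 carries the 5,4'-di-O-benzylgenkwanin-6-yl group on its sp3 carbon and a silyloxy group on C3. It is heated with silyloxyalkyne A3; electrocyclic opening to a vinylketene, [2+2] addition of the alkyne, a second four-electron opening and a six-electron closure should give phenol A1.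
- Merits: A1 has exactly one free phenol, on C8a'' next to the biaryl bond, so the oxygen that must become O1'' is singled out by the mechanism. The methyl ether of unit 1 is in place from the start, and the hindered biaryl is never made by cross-coupling.
- Weak points: A1 still lacks C4'', C3'', C2'' and ring B of unit 2. Acylation at C4a'', chain extension, ring closure, desilylation and debenzylation must follow, five or more operations against three after the key step chosen here. A2 is itself a multistep target that presupposes carbon functionalization at C6 of a finished flavone. The aryl silyl ethers of A1 are labile to the bases normally used to build ring C.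
- Comparison: in regiocontrol of the heterocycle closed after the key step this road is better than the chosen plan, whose step 9 must discriminate two ortho hydroxyls. The chosen plan sets against this a key step that completes the carbon skeleton of unit 1 from two three-step fragments, and a shorter endgame.

Alternative 2: Both pyranone rings are cut at C2=C3 and C2''=C3'' and closed together by a double intramolecular ester Wittig reaction. Bis(acylphosphorane) bis(4-benzyloxybenzoate) A5 is heated in toluene; each ylide carbon attacks the neighbouring aryl ester carbonyl and triphenylphosphine oxide is lost twice, giving protected biflavone A4.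
- Merits: two rings form in one operation. No oxidation is needed. The regiochemistry of each closure is fixed by which phenol carries the aroate, so there is no C5/C8a ambiguity.
- Weak points: the difficulty is moved backwards. A5 presupposes that the tetra-ortho-substituted biaryl bond has already been forged between two different, fully differentiated acylphloroglucinol rings, and that the correct phenol of each has been acylated. Stabilized acyl ylides attack aryl esters only at high temperature, and the ester next to the biaryl bond is crowded. A4 carries a 5-O-methyl group that must be cleaved selectively beside the 7-O-methyl group (feasible by chelation-assisted cleavage with BCl3, which would also remove the benzyl groups, but one more selectivity demand).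
- Comparison: this road is better than the chosen plan in ring C regiocontrol and in avoiding an oxidant. The chosen plan offers much shorter access to its key precursor (from 4 and 7) and an endgame with no selective demethylation.

Alternative 3: Ring A of unit 1 is annulated onto a preformed pyranone by cutting C7–C8 and C5–C6. With LiN(SiMe3)2 the methyl group of pyranone ester A7 is deprotonated and acylated by arylacetyl chloride A8. The resulting C6 carbanion then closes on the ester carbon to give A6, which is the same compound as 15 of the chosen route.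
- Merits: ring C exists before ring A, so the O1–C8a connection is fixed by construction; in this respect the road is clearly better than the chosen plan. The endgame from A6 is identical (steps 10 and 11).
- Weak points: an arylacetyl chloride under excess amide base tends to form a ketene and to O-acylate the extended enolate. The ring-closing nucleophile is a hindered diarylmethyl-type carbanion attacking an ester that is deactivated by conjugation with the pyranone oxygen. LiN(SiMe3)2 acts in the presence of the unit 2 flavone. A8 needs a two-carbon homologation at C8'' of 9 or 10, and A7 needs its own synthesis, so the step count is no lower.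
- Comparison: against the regiochemical advantage, the chosen plan has a ring-forming event of an established type (magnesium methoxide Claisen cyclization of pyrone-masked triketo esters), a milder medium for unit 2, and the steric and hydrogen-bond bias of step 9 backed by a flavanone-equilibration fallback.

Key step: step 8

Assumption: the target structure defines no configuration at the hindered C6–C8'' axis, so the axis is formed without control and every compound from 11 onward is taken as racemic about it.

In the names below, tri-O-benzylapigenin-8-yl stands for 5,7-bis(benzyloxy)-2-[4-(benzyloxy)phenyl]-4-oxo-4H-chromen-8-yl.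

## Route

Step 1
Reactants: 1 4-(benzyloxy)benzaldehyde; 2 diethyl {2-[methoxy(methyl)amino]-2-oxoethyl}phosphonate
Product: 3 (E)-3-[4-(benzyloxy)phenyl]-N-methoxy-N-methylprop-2-enamide
Conditions: NaH, THF, 0 °C to rt
Reagents that add atoms: none
Why: Horner–Wadsworth–Emmons olefination with a stabilized amide phosphonate, which should give the E alkene (the future C2=C3 of the chalcone) under thermodynamic control of the elimination. No stereocentre is formed.

Step 2
Reactants: 4 4-hydroxy-6-methyl-2H-pyran-2-one (triacetic acid lactone); 3 (E)-3-[4-(benzyloxy)phenyl]-N-methoxy-N-methylprop-2-enamide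
Product: 5 6-{(E)-4-[4-(benzyloxy)phenyl]-2-oxobut-3-en-1-yl}-4-hydroxy-2H-pyran-2-one
Conditions: LiN(i-Pr)2 (2.2 equiv), THF, −78 °C; then 3, −78 to 0 °C; aq HCl
Reagents that add atoms: none
Why: C-acylation of the lithium O,C-dianion of a 4-hydroxy-6-methyl-2-pyrone at the methyl carbon (the future C4a) by a Weinreb amide. The chelated tetrahedral adduct persists until the acid quench, so the more acidic product cannot protonate unreacted dianion, and the hard carbanion should add to the amide carbonyl and not to the β-carbon of the cinnamoyl unit.

Step 3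
Reactants: 5 6-{(E)-4-[4-(benzyloxy)phenyl]-2-oxobut-3-en-1-yl}-4-hydroxy-2H-pyran-2-one
Product: 6 6-{(E)-4-[4-(benzyloxy)phenyl]-2-oxobut-3-en-1-yl}-2-oxo-3-(phenyliodonio)-2H-pyran-4-olate (phenyliodonium ylide of 5 at pyrone C3)
Conditions: PhI(OAc)2, Na2CO3, MeOH–H2O, 0 °C to rt
Reagents that add atoms: (diacetoxyiodo)benzene, CC(=O)OI(OC(C)=O)c1ccccc1
Why: Formation of a phenyliodonium ylide (trivalent iodine) from a cyclic β-dicarbonyl compound and PhI(OAc)2. Under carbonate the 4-hydroxypyrone is the only site that is fully ionized, so C3 and not the side-chain methylene should bond to iodine; the ylide is kept cold to avoid thermal aryl migration to oxygen.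

Step 4
Reactants: 7 apigenin (5,7-dihydroxy-2-(4-hydroxyphenyl)-4H-chromen-4-one)
Product: 8 5,7-bis(benzyloxy)-2-[4-(benzyloxy)phenyl]-4H-chromen-4-one (tri-O-benzylapigenin)
Conditions: BnBr (excess), K2CO3, DMF, 80 °C
Reagents that add atoms: benzyl bromide, BrCc1ccccc1
Why: Williamson ether synthesis on all three phenols. The chelated 5-OH reacts last and needs excess bromide and heat; its alkylation is required because a free 5-OH would steer the next step to C6.

Step 5
Reactants: 8 5,7-bis(benzyloxy)-2-[4-(benzyloxy)phenyl]-4H-chromen-4-one
Product: 9 5,7-bis(benzyloxy)-2-[4-(benzyloxy)phenyl]-8-iodo-4H-chromen-4-one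
Conditions: N-iodosuccinimide, CF3CO2H (cat.), MeCN, rt
Reagents that add atoms: N-iodosuccinimide, O=C1CCC(=O)N1I
Why: Electrophilic aromatic iodination. In 5,7-di-O-alkylated flavones the position between O7 and the ring oxygen (C8) is attacked, whereas C6 is favoured only under direction of a free 5-OH; ring B is deactivated by conjugation with the pyranone.

Step 6
Reactants: 9 5,7-bis(benzyloxy)-2-[4-(benzyloxy)phenyl]-8-iodo-4H-chromen-4-one
Product: 10 5,7-bis(benzyloxy)-2-[4-(benzyloxy)phenyl]-8-(4,4,5,5-tetramethyl-1,3,2-dioxaborolan-2-yl)-4H-chromen-4-one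
Conditions: B2pin2, PdCl2(dppf), KOAc, 1,4-dioxane, 90 °C
Reagents that add atoms: bis(pinacolato)diboron, CC1(C)OB(OC1(C)C)B1OC(C)(C)C(C)(C)O1
Why: Miyaura borylation of an aryl iodide with B2pin2 under catalysis by zerovalent palladium generated from PdCl2(dppf). Acetate is too weak a base to trigger Suzuki coupling of the product with unreacted 9.

Step 7
Reactants: 6 phenyliodonium ylide of 5; 10 5,7-bis(benzyloxy)-2-[4-(benzyloxy)phenyl]-8-(4,4,5,5-tetramethyl-1,3,2-dioxaborolan-2-yl)-4H-chromen-4-one
Product: 11 6-{(E)-4-[4-(benzyloxy)phenyl]-2-oxobut-3-en-1-yl}-4-hydroxy-3-(tri-O-benzylapigenin-8-yl)-2H-pyran-2-one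
Conditions: Pd(OAc)2, P(t-Bu)3·HBF4, LiOH·H2O, DME–H2O, rt; then dil. HCl
Reagents that add atoms: none
Why: Suzuki–Miyaura-type coupling in which the iodonium ylide of a cyclic β-dicarbonyl compound is the electrophile: zerovalent palladium inserts into the C3–I bond with release of iodobenzene, the aryl group is transferred from the hydroxide-activated boronate and reductive elimination forms the pyrone C3–C8'' bond (the future C6–C8'' bond). The electron-rich, bulky P(t-Bu)3 ligand is chosen because both partners are flanked by two ortho oxygens, and the reaction runs at room temperature, which spares the enone side chain.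

Step 8
Reactants: 11 6-{(E)-4-[4-(benzyloxy)phenyl]-2-oxobut-3-en-1-yl}-4-hydroxy-3-(tri-O-benzylapigenin-8-yl)-2H-pyran-2-one
Product: 13 (E)-3-[4-(benzyloxy)phenyl]-1-[2,4,6-trihydroxy-3-(tri-O-benzylapigenin-8-yl)phenyl]prop-2-en-1-one, via open-chain triketo methyl ester 12 (not isolated)
Conditions: Mg(OMe)2 (excess), MeOH–THF, reflux; then cold dil. HCl
Reagents that add atoms: none
Why: Mg(OMe)2 first ionizes the 4-hydroxypyrone and the side-chain methylene; methoxide then adds to the lactone carbonyl (pyrone C2, the future C5) and the ring opens to the magnesium-chelated triketo methyl ester 12. In 12 the C4a methylene lies between the C4 and C8a carbonyls and is the most acidic carbon, and its magnesium enolate attacks the C5 ester carbon in a 6-exo-trig Claisen (Dieckmann-type) closure that forms C4a–C5 and ring A of unit 1. Loss of methoxide gives a 2-acylcyclohexane-1,3,5-trione that enolizes three times to the phloroglucinol, which makes the sequence irreversible. The closest known reaction type is the magnesium methoxide cyclization of 3,5,7-triketo esters and of their 4-hydroxy-2-pyrone forms to acylphloroglucinols. No stereocentre is formed, and the C6–C8'' axis is already present in 11. The step needs Claisen folding to win over three rivals: the aldol fold (C6 onto C4), conjugate addition of C8 to the enone carbon C2, and retro-Claisen cleavage of the chain at C4a–C4. The aryl group on C6 makes the aldol adduct quaternary at C6, so it cannot dehydrate to an arene and remains reversible, the planar magnesium chelate of the C4/C8a diketone holds the enone terminus away from C8, and aromatization drains the reversible side equilibria toward 13. Cold dilute acid in the work-up is meant to free chalcone 13 before ring C can close.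

Step 9
Reactants: 13 (E)-3-[4-(benzyloxy)phenyl]-1-[2,4,6-trihydroxy-3-(tri-O-benzylapigenin-8-yl)phenyl]prop-2-en-1-one
Product: 15 2-[4-(benzyloxy)phenyl]-5,7-dihydroxy-6-(tri-O-benzylapigenin-8-yl)-4H-chromen-4-one, via 6-aryl flavanone 14 (not isolated)
Conditions: I2 (10 mol %), DMSO, 120–130 °C
Reagents that add atoms: none
Why: Iodine–DMSO oxidative cyclization of a 2'-hydroxychalcone: oxa-Michael closure to flavanone 14, α-iodination and loss of HI, with DMSO returning iodide to iodine. Closure should use the C8a hydroxyl because the C5 hydroxyl is shielded on both faces by the perpendicular unit 2 ring (its O7'' benzyl ether and its ring oxygen) and is held in the stronger, buttressed hydrogen bond to C4=O. Loss of the acid-labile 5''-O-benzyl group here would be harmless, since that phenol stays chelated in step 10 and is freed in step 11 anyway.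

Step 10
Reactants: 15 2-[4-(benzyloxy)phenyl]-5,7-dihydroxy-6-(tri-O-benzylapigenin-8-yl)-4H-chromen-4-one
Product: 16 2-[4-(benzyloxy)phenyl]-5-hydroxy-7-methoxy-6-(tri-O-benzylapigenin-8-yl)-4H-chromen-4-one
Conditions: MeI (1.2 equiv), K2CO3, acetone, reflux
Reagents that add atoms: iodomethane, CI
Why: Williamson methylation of the only unchelated phenol. The 5-OH is hydrogen-bonded to C4=O and flanked by unit 2, so with a small excess of MeI and a weak base only O7 should react.

Step 11
Reactants: 16 2-[4-(benzyloxy)phenyl]-5-hydroxy-7-methoxy-6-(tri-O-benzylapigenin-8-yl)-4H-chromen-4-one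
Product: 17 6-[5,7-dihydroxy-2-(4-hydroxyphenyl)-4-oxo-4H-chromen-8-yl]-5-hydroxy-2-(4-hydroxyphenyl)-7-methoxy-4H-chromen-4-one (6,8''-biapigenin 7-methyl ether)
Conditions: H2 (1 atm), Pd/C (10 wt % Pd), THF–MeOH, rt
Reagents that add atoms: none
Why: Hydrogenolysis of four aryl benzyl ethers over Pd/C. The methyl ether, the flavone enones and the biaryl bond are inert under these conditions.

## Compound list

1 | 4-(benzyloxy)benzaldehyde | O=Cc1ccc(OCc2ccccc2)cc1 | starting material
2 | diethyl {2-[methoxy(methyl)amino]-2-oxoethyl}phosphonate | CCOP(=O)(CC(=O)N(C)OC)OCC | starting material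
3 | (E)-3-[4-(benzyloxy)phenyl]-N-methoxy-N-methylprop-2-enamide | CON(C)C(=O)/C=C/c1ccc(OCc2ccccc2)cc1 | intermediate
4 | 4-hydroxy-6-methyl-2H-pyran-2-one (triacetic acid lactone) | Cc1cc(O)cc(=O)o1 | starting material
5 | 6-{(E)-4-[4-(benzyloxy)phenyl]-2-oxobut-3-en-1-yl}-4-hydroxy-2H-pyran-2-one | O=C(/C=C/c1ccc(OCc2ccccc2)cc1)Cc1cc(O)cc(=O)o1 | intermediate
6 | 6-{(E)-4-[4-(benzyloxy)phenyl]-2-oxobut-3-en-1-yl}-2-oxo-3-(phenyliodonio)-2H-pyran-4-olate (phenyliodonium ylide of 5) | O=C(/C=C/c1ccc(OCc2ccccc2)cc1)Cc1cc([O-])c([I+]c2ccccc2)c(=O)o1 | intermediate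
7 | apigenin (5,7-dihydroxy-2-(4-hydroxyphenyl)-4H-chromen-4-one) | O=c1cc(-c2ccc(O)cc2)oc2cc(O)cc(O)c12 | starting material
8 | 5,7-bis(benzyloxy)-2-[4-(benzyloxy)phenyl]-4H-chromen-4-one (tri-O-benzylapigenin) | O=c1cc(-c2ccc(OCc3ccccc3)cc2)oc2cc(OCc3ccccc3)cc(OCc3ccccc3)c12 | intermediate
9 | 5,7-bis(benzyloxy)-2-[4-(benzyloxy)phenyl]-8-iodo-4H-chromen-4-one | O=c1cc(-c2ccc(OCc3ccccc3)cc2)oc2c(I)c(OCc3ccccc3)cc(OCc3ccccc3)c12 | intermediate
10 | 5,7-bis(benzyloxy)-2-[4-(benzyloxy)phenyl]-8-(4,4,5,5-tetramethyl-1,3,2-dioxaborolan-2-yl)-4H-chromen-4-one | O=c1cc(-c2ccc(OCc3ccccc3)cc2)oc2c(B3OC(C)(C)C(C)(C)O3)c(OCc3ccccc3)cc(OCc3ccccc3)c12 | intermediate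
11 | 6-{(E)-4-[4-(benzyloxy)phenyl]-2-oxobut-3-en-1-yl}-4-hydroxy-3-(tri-O-benzylapigenin-8-yl)-2H-pyran-2-one | O=C(/C=C/c1ccc(OCc2ccccc2)cc1)Cc1cc(O)c(-c2c(OCc3ccccc3)cc(OCc3ccccc3)c3c(=O)cc(-c4ccc(OCc5ccccc5)cc4)oc23)c(=O)o1 | intermediate
12 | methyl (E)-9-[4-(benzyloxy)phenyl]-3,5,7-trioxo-2-(tri-O-benzylapigenin-8-yl)non-8-enoate (magnesium chelate in the flask; not isolated) | COC(=O)C(C(=O)CC(=O)CC(=O)/C=C/c1ccc(OCc2ccccc2)cc1)c1c(OCc2ccccc2)cc(OCc2ccccc2)c2c(=O)cc(-c3ccc(OCc4ccccc4)cc3)oc12 | intermediate
13 | (E)-3-[4-(benzyloxy)phenyl]-1-[2,4,6-trihydroxy-3-(tri-O-benzylapigenin-8-yl)phenyl]prop-2-en-1-one | O=C(/C=C/c1ccc(OCc2ccccc2)cc1)c1c(O)cc(O)c(-c2c(OCc3ccccc3)cc(OCc3ccccc3)c3c(=O)cc(-c4ccc(OCc5ccccc5)cc4)oc23)c1O | intermediate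
14 | 2-[4-(benzyloxy)phenyl]-5,7-dihydroxy-6-(tri-O-benzylapigenin-8-yl)chroman-4-one (racemic at C2; not isolated) | O=C1CC(c2ccc(OCc3ccccc3)cc2)Oc2cc(O)c(-c3c(OCc4ccccc4)cc(OCc4ccccc4)c4c(=O)cc(-c5ccc(OCc6ccccc6)cc5)oc34)c(O)c21 | intermediate
15 | 2-[4-(benzyloxy)phenyl]-5,7-dihydroxy-6-(tri-O-benzylapigenin-8-yl)-4H-chromen-4-one | Oc1cc2oc(-c3ccc(OCc4ccccc4)cc3)cc(=O)c2c(O)c1-c1c(OCc2ccccc2)cc(OCc2ccccc2)c2c(=O)cc(-c3ccc(OCc4ccccc4)cc3)oc12 | intermediate
16 | 2-[4-(benzyloxy)phenyl]-5-hydroxy-7-methoxy-6-(tri-O-benzylapigenin-8-yl)-4H-chromen-4-one | COc1cc2oc(-c3ccc(OCc4ccccc4)cc3)cc(=O)c2c(O)c1-c1c(OCc2ccccc2)cc(OCc2ccccc2)c2c(=O)cc(-c3ccc(OCc4ccccc4)cc3)oc12 | intermediate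
17 | 6-[5,7-dihydroxy-2-(4-hydroxyphenyl)-4-oxo-4H-chromen-8-yl]-5-hydroxy-2-(4-hydroxyphenyl)-7-methoxy-4H-chromen-4-one | COc1cc2oc(-c3ccc(O)cc3)cc(=O)c2c(O)c1-c1c(O)cc(O)c2c(=O)cc(-c3ccc(O)cc3)oc12 | target

## Step count and least certain steps

Total: 11 steps. Longest linear sequence: 8 steps (from 7 through steps 4–11, or from 1 through steps 1–3 and 7–11).

Step 8 (key step). The doubly ionized, hindered 3-arylpyronate may resist methoxide attack at the lactone carbonyl. During the long heating the chain may then be consumed before it folds, by retro-Claisen cleavage of the cinnamoyl ketone or by conjugate addition of the C8 carbanion to the enone. Fallback: the fold is given up and the C6–C8'' bond is made by cross-coupling of two flavones, setting out from boronate 10 and rejoining the route at 16. Commercial genkwanin F1 is benzylated at its unchelated 4'-OH (BnBr, K2CO3, acetone) to 4'-O-benzylgenkwanin F2. Iodination at C6 under direction of the free 5-OH (BnMe3N·ICl2, CaCO3, CH2Cl2–MeOH) gives 6-iodo-4'-O-benzylgenkwanin F3. Suzuki–Miyaura coupling of F3 with 10 (Pd(OAc)2, SPhos, K3PO4, toluene–H2O, 100 °C) should give 16.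

Step 7. Transmetalation from a di-ortho-substituted, electron-rich boronate is slow, so protodeboronation of 10 and decomposition of ylide 6 may outrun the coupling. Fallback: ligand coupling on lead replaces palladium catalysis, setting out from iodide 9 and pyrone 5 and returning at 11. Iodide 9 is stannylated ((Bu3Sn)2, Pd(PPh3)4, toluene, 110 °C) to 8-(tributylstannyl)-tri-O-benzylapigenin F4. Tin–lead exchange (Pb(OAc)4, Hg(OAc)2 cat., CHCl3, 40 °C) gives (tri-O-benzylapigenin-8-yl)lead triacetate F5, which C-arylates the 4-hydroxypyrone 5 at C3 (pyridine, CHCl3, 40–60 °C). This ligand coupling on tetravalent lead is established for cyclic β-dicarbonyl compounds with 2,6-dioxygenated aryl groups and is helped, not hindered, by ortho substituents.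

Step 9. Site selectivity of the oxa-Michael closure may be poor, with ring C closing in part through the C5 hydroxyl. Nuclear iodination of the free phloroglucinol ring at C8 may also occur, but that would be erased in step 11. Fallback: closure and oxidation are separated, setting out from 13 and returning at 15. Chalcone 13 is cyclized under reversible conditions (NaOAc, EtOH, reflux), in which 6-aryl flavanone 14 and its 8-aryl isomer, 2-[4-(benzyloxy)phenyl]-5,7-dihydroxy-8-(tri-O-benzylapigenin-8-yl)chroman-4-one F6, interconvert through 13. Flavanone 14 is isolated by chromatography and F6 is resubjected to the same conditions. Flavanone 14 is then dehydrogenated with DDQ in 1,4-dioxane at reflux, neutral conditions under which ring C should not reopen, to give 15.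

Step 3. The iodine reagent may attack the enolizable side-chain methylene or degrade the enone chain oxidatively instead of forming the ylide cleanly at C3. Fallback: the order of events is reversed, setting out from 4 and 10 and returning at 11. Triacetic acid lactone 4 is converted into its own ylide, 6-methyl-2-oxo-3-(phenyliodonio)-2H-pyran-4-olate F7 (PhI(OAc)2, Na2CO3, H2O). F7 is coupled with 10 under the conditions of step 7 to 4-hydroxy-6-methyl-3-(tri-O-benzylapigenin-8-yl)-2H-pyran-2-one F8. The O,C-dianion of F8 (LiN(i-Pr)2, 2.1 equiv, THF, −78 °C) is acylated with 3 as in step 2. The price is exposure of the flavone to lithium amide, which is why this order is held in reserve.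

## Further compounds

F1 | step 8 | genkwanin (5-hydroxy-2-(4-hydroxyphenyl)-7-methoxy-4H-chromen-4-one) | COc1cc(O)c2c(=O)cc(-c3ccc(O)cc3)oc2c1
F2 | step 8 | 4'-O-benzylgenkwanin (2-[4-(benzyloxy)phenyl]-5-hydroxy-7-methoxy-4H-chromen-4-one) | COc1cc(O)c2c(=O)cc(-c3ccc(OCc4ccccc4)cc3)oc2c1
F3 | step 8 | 6-iodo-4'-O-benzylgenkwanin (2-[4-(benzyloxy)phenyl]-5-hydroxy-6-iodo-7-methoxy-4H-chromen-4-one) | COc1cc2oc(-c3ccc(OCc4ccccc4)cc3)cc(=O)c2c(O)c1I
F4 | step 7 | 8-(tributylstannyl)-tri-O-benzylapigenin | CCCC[Sn](CCCC)(CCCC)c1c(OCc2ccccc2)cc(OCc2ccccc2)c2c(=O)cc(-c3ccc(OCc4ccccc4)cc3)oc12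
F5 | step 7 | (tri-O-benzylapigenin-8-yl)lead triacetate | CC(=O)O[Pb](OC(C)=O)(OC(C)=O)c1c(OCc2ccccc2)cc(OCc2ccccc2)c2c(=O)cc(-c3ccc(OCc4ccccc4)cc3)oc12
F6 | step 9 | 2-[4-(benzyloxy)phenyl]-5,7-dihydroxy-8-(tri-O-benzylapigenin-8-yl)chroman-4-one (racemic at C2) | O=C1CC(c2ccc(OCc3ccccc3)cc2)Oc2c(-c3c(OCc4ccccc4)cc(OCc4ccccc4)c4c(=O)cc(-c5ccc(OCc6ccccc6)cc5)oc34)c(O)cc(O)c21
F7 | step 3 | 6-methyl-2-oxo-3-(phenyliodonio)-2H-pyran-4-olate | Cc1cc([O-])c([I+]c2ccccc2)c(=O)o1
F8 | step 3 | 4-hydroxy-6-methyl-3-(tri-O-benzylapigenin-8-yl)-2H-pyran-2-one | Cc1cc(O)c(-c2c(OCc3ccccc3)cc(OCc3ccccc3)c3c(=O)cc(-c4ccc(OCc5ccccc5)cc4)oc23)c(=O)o1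
A1 | alternative 1 | 6-[2-hydroxy-4,6-bis(triisopropylsilyloxy)phenyl]-5,4'-di-O-benzylgenkwanin | COc1cc2oc(-c3ccc(OCc4ccccc4)cc3)cc(=O)c2c(OCc2ccccc2)c1-c1c(O)cc(O[Si](C(C)C)(C(C)C)C(C)C)cc1O[Si](C(C)C)(C(C)C)C(C)C
A2 | alternative 1 | 4-(5,4'-di-O-benzylgenkwanin-6-yl)-3-(triisopropylsilyloxy)cyclobut-2-en-1-one (racemic) | O=C1C=C(O[Si](C(C)C)(C(C)C)C(C)C)C1c1c(OC)cc2oc(-c3ccc(OCc4ccccc4)cc3)cc(=O)c2c1OCc1ccccc1
A3 | alternative 1 | (triisopropylsilyloxy)ethyne | C#CO[Si](C(C)C)(C(C)C)C(C)C
A4 | alternative 2 | 5-O-methyl-5'',7'',4',4'''-tetra-O-benzyl derivative of the target | COc1cc2oc(-c3ccc(OCc4ccccc4)cc3)cc(=O)c2c(OC)c1-c1c(OCc2ccccc2)cc(OCc2ccccc2)c2c(=O)cc(-c3ccc(OCc4ccccc4)cc3)oc12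
A5 | alternative 2 | biaryl bis[(triphenylphosphoranylidene)acetyl] bis(4-benzyloxybenzoate) (ring A of unit 1: 5,7-dimethoxy; ring A of unit 2: 5'',7''-dibenzyloxy; aroates on O8a and O8a'') | COc1cc(OC(=O)c2ccc(OCc3ccccc3)cc2)c(C(=O)C=P(c2ccccc2)(c2ccccc2)c2ccccc2)c(OC)c1-c1c(OCc2ccccc2)cc(OCc2ccccc2)c(C(=O)C=P(c2ccccc2)(c2ccccc2)c2ccccc2)c1OC(=O)c1ccc(OCc2ccccc2)cc1
A6 | alternative 3 | 2-[4-(benzyloxy)phenyl]-5,7-dihydroxy-6-(tri-O-benzylapigenin-8-yl)-4H-chromen-4-one (identical with 15) | Oc1cc2oc(-c3ccc(OCc4ccccc4)cc3)cc(=O)c2c(O)c1-c1c(OCc2ccccc2)cc(OCc2ccccc2)c2c(=O)cc(-c3ccc(OCc4ccccc4)cc3)oc12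
A7 | alternative 3 | methyl 6-[4-(benzyloxy)phenyl]-2-methyl-4-oxo-4H-pyran-3-carboxylate | COC(=O)c1c(C)oc(-c2ccc(OCc3ccccc3)cc2)cc1=O
A8 | alternative 3 | (tri-O-benzylapigenin-8-yl)acetyl chloride | O=C(Cl)Cc1c(OCc2ccccc2)cc(OCc2ccccc2)c2c(=O)cc(-c3ccc(OCc4ccccc4)cc3)oc12
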